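The runs were generated by integration with constants of no real substance; the scatter is artificial.

| flask | starting material | reagent | second catalyst | precatalyst | remark |
|---|---|---|---|---|---|
| birch | 0.30 M | 1.1 equiv | 5 mol% | 8.2 mol% | the very flask that is asked about, followed so far |
| flask | 0.30 M | 1.10 equiv | 5 mol% | 8.2 mol% |  |

birch run (percent of the starting material charged)

| time / min | target / % | starting material / % |
|---|---|---|
| 2.50 | 1.2 | 63.1 |
| 6.00 | 3.8 | 28.4 |
| 15.0 | 16.1 | 4.9 |
| 30.0 | 28.1 | 0 |

(scatter of a reading: 1 percentage point)

- "the catalyst" is free catalyst with its forms; second catalyst is a second catalyst
- no earlier run changes the charge of reagent; that part of a forecast is a guess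
- no earlier run changes the charge of precatalyst; that part of a forecast is a guess

- factor on the rate of making target when 30 % of the starting material are converted if reagent is charged twice over
- factor on the rate when 30 % of the starting material are converted if precatalyst is charged at 0.8 mol% instead

Starting material, the limiting reagent, falls far faster than target rises: at 6.00 min this flask holds 28.4 % of it and 3.8 % target. I carry the run-down half-life, the time in which starting material halves, which that reading puts at 3.30 min.

At 2.50 min, just past the 30 % mark, target stands at 1.2 %, so reagent is still near its charge. Doubling it gives a factor of 2 if the target step takes one reagent and 1 if that step ignores it, and no run narrows this bracket.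

For precatalyst, my floor is the charge ratio, 0.0976, a rate in step with the charge, and my roof starts at 1, a rate that ignores it. Target's gain slows 1.71-fold from the span ending at 15.0 min to the next. Yet the unseen share, neither starting material nor target, reads 79.0 % at 15.0 min and 71.9 % at 30.0 min, and reagent, counted at one per target, then stands near 74.5 % of its own charge. So I read part of the unseen share as dead, a loss running beside the target step. If the half-life stretches with the charge to 33.9 min, that loss gets ten times as long, so I lower the roof to 0.5, as a judgement.

The forecast says 1.4 for doubled reagent and 0.6 for the smaller precatalyst charge, “I guess 0.6, very uncertain”: inside the first bracket, above my roof.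

The simulation gives 1.93 and 0.224, both inside my brackets.

    starting material + free catalyst → free catalyst + intermediate (k = 0.110 M⁻¹ s⁻¹)
    reagent + second catalyst + intermediate → second catalyst + target (k = 0.150 M⁻² s⁻¹)
    precatalyst → free catalyst (k = 0.0480 s⁻¹)
    starting material + intermediate → side product (k = 0.0170 M⁻¹ s⁻¹)

At 3.24 min in this flask, intermediate's half-life is 4.1 min by the side step and 16 min by the target step, both longer than the run-down half-life as read from the run, and the target step uses intermediate at 0.26 of the side step's rate. With twice the precatalyst, the time to 30 % conversion is 0.607 of its value in this flask, and that factor, applied to the half-life read here, gives an estimate of about 2.00 min.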